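**Retrosynthetic overview**
1. Target 11 is cut at the C2–C1' bond into chromone core 5 and a heptadecyl radical from stearic acid derivative 8 (new decarboxylative C2–H alkylation of the protonated chromone).
2. Chromone 5 is cut at C2 into acetophenone 3 and a one-carbon unit (orthoformate); this closes the pyranone ring.
3. Acetophenone 3 comes from commercial phloroacetophenone 1 by double C-methylation.
4. Ring order: the benzene ring is bought in 1, the pyranone ring is formed in step 2, and the side chain is attached last.

Assumption: the target SMILES has no stereocentre, so the compound is achiral and there is no configuration to set.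

**Step 1**
Reactants: 1 2',4',6'-trihydroxyacetophenone (phloroacetophenone)
Product: 3 1-(2,4,6-trihydroxy-3,5-dimethylphenyl)ethan-1-one, via 3-methylphloroacetophenone 2 (not isolated)
Conditions: MeI (2.1 equiv), NaOMe (2.2 equiv), MeOH, 0 → 65 °C; aq HCl work-up
Reagents that add atoms: iodomethane CI
Why: Base-mediated electrophilic C-methylation (SN2 attack of the ambident phloroglucinol phenoxide through carbon, first at C3 then at C5) is the established entry to 3,5-di-C-methylphloroacetophenones, and limiting MeI to two equivalents suppresses gem-dimethylation and O-methylation.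

**Step 2**
Reactants: 3 1-(2,4,6-trihydroxy-3,5-dimethylphenyl)ethan-1-one
Product: 5 5,7-dihydroxy-6,8-dimethyl-4H-chromen-4-one, via 4-ethoxychromenylium perchlorate 4 (not isolated)
Conditions: HC(OEt)3 (6 equiv), 70% aq HClO4 (1.2 equiv), 0 → 25 °C; then H2O, 95 °C
Reagents that add atoms: triethyl orthoformate CCOC(OCC)OCC; water O
Why: Acid-mediated orthoformate cyclocondensation (Claisen-type C-formylation of the acetyl enol by the diethoxycarbenium ion, ring closure by an ortho-hydroxyl, O-ethylation to the 4-ethoxybenzopyrylium salt, then hydrolysis) is the classical chromone synthesis for polyhydroxyacetophenones, and every ring carbon of 3 is blocked so only the acetyl group reacts; salt 4 is kept wet and hydrolysed directly.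

**Step 3**
Reactants: 6 stearoyl chloride (octadecanoyl chloride); 7 N-hydroxyphthalimide
Product: 8 1,3-dioxoisoindolin-2-yl octadecanoate
Conditions: Et3N (1.2 equiv), CH2Cl2, 0 → 25 °C
Reagents that add atoms: none
Why: Schotten–Baumann-type O-acylation of the N-hydroxyimide by an acid chloride is the standard preparation of redox-active esters.

**Step 4**
Reactants: 5 5,7-dihydroxy-6,8-dimethyl-4H-chromen-4-one; 8 1,3-dioxoisoindolin-2-yl octadecanoate
Product: 11 2-heptadecyl-5,7-dihydroxy-6,8-dimethyl-4H-chromen-4-one, via chromenylium triflate 9 (not isolated), via 2-heptadecylchromenylium triflate 10 (not isolated)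
Conditions: 8 (1.5 equiv), TfOH (2.0 equiv), 4CzIPN (2,4,5,6-tetra(carbazol-9-yl)isophthalonitrile, 3 mol %), MeCN/ClCH2CH2Cl 1:1, 450 nm LEDs, 25 °C, argon; then aq NaHCO3
Reagents that add atoms: none
Why: Proposed new method: triflic acid turns 5 into the 4-hydroxybenzopyrylium salt 9, an oxygen analogue of a protonated quinoline whose only electrophilic C–H position is C2; excited 4CzIPN reduces 8 to the nucleophilic heptadecyl radical (loss of CO2 and phthalimide anion), which adds at C2, the adduct radical cation loses the C2 proton to a pyranyl radical that the oxidised photocatalyst converts to 10 (redox-neutral overall), and bicarbonate releases chromone 11; the cationic, electron-poor phenols are poor hydrogen-atom donors, so no O-protection is planned; the closest known reaction types are the photoredox Minisci alkylation of protonated azines with N-acyloxyphthalimides and the decarboxylative Giese addition to chromones, which stops at the chromanone.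

**Compound list**
1 | 2',4',6'-trihydroxyacetophenone | CC(=O)c1c(O)cc(O)cc1O | starting material
2 | 1-(2,4,6-trihydroxy-3-methylphenyl)ethan-1-one | CC(=O)c1c(O)cc(O)c(C)c1O | intermediate
3 | 1-(2,4,6-trihydroxy-3,5-dimethylphenyl)ethan-1-one | CC(=O)c1c(O)c(C)c(O)c(C)c1O | intermediate
4 | 4-ethoxy-5,7-dihydroxy-6,8-dimethylchromenylium perchlorate | CCOc1cc[o+]c2c(C)c(O)c(C)c(O)c12.[O-]Cl(=O)(=O)=O | intermediate
5 | 5,7-dihydroxy-6,8-dimethyl-4H-chromen-4-one | O=c1ccoc2c(C)c(O)c(C)c(O)c12 | intermediate
6 | stearoyl chloride (octadecanoyl chloride) | CCCCCCCCCCCCCCCCCC(=O)Cl | starting material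
7 | N-hydroxyphthalimide | O=C1c2ccccc2C(=O)N1O | starting material
8 | 1,3-dioxoisoindolin-2-yl octadecanoate | CCCCCCCCCCCCCCCCCC(=O)ON1C(=O)c2ccccc2C1=O | intermediate
9 | 4,5,7-trihydroxy-6,8-dimethylchromenylium trifluoromethanesulfonate | Oc1cc[o+]c2c(C)c(O)c(C)c(O)c12.[O-]S(=O)(=O)C(F)(F)F | intermediate
10 | 2-heptadecyl-4,5,7-trihydroxy-6,8-dimethylchromenylium trifluoromethanesulfonate | CCCCCCCCCCCCCCCCCc1cc(O)c2c(O)c(C)c(O)c(C)c2[o+]1.[O-]S(=O)(=O)C(F)(F)F | intermediate
11 | 2-heptadecyl-5,7-dihydroxy-6,8-dimethyl-4H-chromen-4-one | CCCCCCCCCCCCCCCCCc1cc(=O)c2c(O)c(C)c(O)c(C)c2o1 | target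

**Totals**
Total step count: 4. Longest linear sequence: 3 steps (1 → 3 → 5 → 11); step 3 is a one-step side branch.

**Steps most likely to fail**

Step 4 (the proposed new step). The primary radical may add too slowly to the strongly donor-stabilised cation 9, or the adduct may end as the chromanone. The fallback uses known chemistry and builds the chain before the ring. It sets out from 3: the lithium polyanion made with LiN(SiMe3)2 (5 equiv) in THF at −78 °C is C-acylated at the acetyl carbon with stearoyl chloride 6 (Claisen-type acylation). This gives 1-(2,4,6-trihydroxy-3,5-dimethylphenyl)icosane-1,3-dione F1. Heating F1 with catalytic H2SO4 in AcOH at 100 °C closes the pyranone ring by cyclodehydration, and the fallback comes back to the route at 11.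

Step 1. Mono-methyl, gem-dimethyl and O-methyl by-products may dominate. The fallback sets out from 1: a double Mannich reaction with aqueous formaldehyde and dimethylamine in EtOH gives 1-[3,5-bis(dimethylaminomethyl)-2,4,6-trihydroxyphenyl]ethan-1-one F2. Heating F2 with NaBH4 in EtOH expels the amine to give ortho-quinone methides, which the hydride reduces to the two C-methyl groups, and the fallback comes back to the route at 3.

Step 2. The orthoformate condensation may be sluggish on the hindered, chelated ketone, and the perchlorate salt needs care. The fallback sets out from 3: Claisen formylation of the polyanion (NaH, 4.5 equiv, ethyl formate, THF) and acidic quench give racemic 2,5,7-trihydroxy-6,8-dimethylchroman-4-one F3. Dehydration of F3 with HCl in AcOH at 80 °C gives the chromone, and the fallback comes back to the route at 5.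

**Further compounds**
F1 | step 4 | 1-(2,4,6-trihydroxy-3,5-dimethylphenyl)icosane-1,3-dione | CCCCCCCCCCCCCCCCCC(=O)CC(=O)c1c(O)c(C)c(O)c(C)c1O
F2 | step 1 | 1-[3,5-bis(dimethylaminomethyl)-2,4,6-trihydroxyphenyl]ethan-1-one | CC(=O)c1c(O)c(CN(C)C)c(O)c(CN(C)C)c1O
F3 | step 2 | racemic 2,5,7-trihydroxy-6,8-dimethylchroman-4-one | O=C1CC(O)Oc2c(C)c(O)c(C)c(O)c12
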